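**Retrosynthetic overview**

1. The target comes from a fully silylated flavanone by global desilylation. Its C4 ketone is carried through the key step as a C4 carbinol bearing one extra ester carbon, which is excised afterwards (ester to CH2OH, then periodate cleavage).
2. Ring C is cut at O1–C2 and C4–C4a into a 2-alkyl-5-silyloxyresorcinol (ring A with the complete side chain) and an (E)-4-aryl-2-oxobut-3-enoate (ring B plus C2–C3–C4). Forward, a chiral magnesium bisoxazoline catalyst joins them by oxa-Michael addition then Friedel–Crafts closure and sets C2. Rings A and B are bought (benzene-1,3,5-triol, 2,4-dihydroxybenzaldehyde); ring C is the only ring formed.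
3. Enabling feature: ring A is a phloroglucinol, so C4a lies between the oxygen-bearing carbons C5 and C8a, and O1/C4a act as an O,C-bisnucleophile. With O5 silylated and the side chain on C8, the hydroxyls on C7 and C8a are equivalent and each has one free ortho carbon, so only the 8-alkyl chromane can form. C4 is a ketone, so it can enter as the keto carbon of an α-keto ester.
4. Side chain: trans-alkylation of (4S)-4-methyloxolan-2-one with prenyl bromide sets both side-chain centres. The derived lactol is joined to lithiated ring A, and the benzylic hydroxyl is removed by ionic hydrogenation.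

Key step: step 11

Assumption: (4S)-4-methyloxolan-2-one is taken as a purchasable chiral-pool lactone.
Assumption: the (S,S)-ligand is taken to give the 2S series; the sense has to be checked on a model phenol, and the (R,R)-ligand is used with no other change if it is opposite.
Abbreviations in names: TBS = tert-butyl(dimethyl)silyl, TIPS = tri(propan-2-yl)silyl, MOM = methoxymethyl.

**Route**

Step 1
Reactants: 1 (4S)-4-methyloxolan-2-one; 2 1-bromo-3-methylbut-2-ene
Product: 4 (3S,4S)-4-methyl-3-(3-methylbut-2-en-1-yl)oxolan-2-one, via lithium enolate 3 (not isolated)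
Conditions: LiN(i-Pr)2, THF, −78 °C; then 2, −78 → −30 °C
Reagents that add atoms: none
Why: The lithium enolate 3 should be alkylated on the face anti to the C4 methyl group, so the new C3 centre is expected mainly trans to it (substrate-controlled enolate alkylation of a β-substituted γ-butyrolactone).

Step 2
Reactants: 4 (3S,4S)-4-methyl-3-(3-methylbut-2-en-1-yl)oxolan-2-one
Product: 5 (3S,4S)-4-methyl-3-(3-methylbut-2-en-1-yl)oxolan-2-ol (both anomers)
Conditions: i-Bu2AlH, CH2Cl2, −78 °C; aq. potassium sodium tartrate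
Reagents that add atoms: none
Why: Hydride addition at −78 °C should stop at the aluminium hemiacetal, which gives the lactol on work-up (partial reduction of a lactone) without touching the two set centres.

Step 3
Reactants: 6 benzene-1,3,5-triol
Product: 7 5-(TIPS-oxy)benzene-1,3-diol
Conditions: i-Pr3SiCl (1.0 equiv), imidazole, DMF, 0 °C → rt
Reagents that add atoms: chlorotri(propan-2-yl)silane, CC(C)[Si](Cl)(C(C)C)C(C)C
Why: One equivalent of the bulky silyl chloride should give mainly the mono-ether of the symmetric triol (statistical monosilylation), which is separable from water-soluble 6 and from over-silylated material.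

Step 4
Reactants: 7 5-(TIPS-oxy)benzene-1,3-diol
Product: 8 [3,5-bis(methoxymethoxy)phenoxy]tri(propan-2-yl)silane
Conditions: MeOCH2Cl (2.5 equiv), i-Pr2NEt, CH2Cl2, 0 °C → rt
Reagents that add atoms: chloro(methoxy)methane, COCCl
Why: O-alkylation of both phenols with the chloromethyl ether and a hindered amine base is routine (acetal-type ether formation) and installs the two groups that direct the metalation in step 5.

Step 5
Reactants: 8 [3,5-bis(methoxymethoxy)phenoxy]tri(propan-2-yl)silane; 5 (3S,4S)-4-methyl-3-(3-methylbut-2-en-1-yl)oxolan-2-ol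
Product: 10 (2S)-1-[2,6-bis(MOM-oxy)-4-(TIPS-oxy)phenyl]-2-[(2S)-1-hydroxypropan-2-yl]-5-methylhex-4-en-1-ol (both C1 epimers), via aryllithium 9 (not isolated)
Conditions: 8 (2.3 equiv), n-BuLi (2.2 equiv), THF, 0 °C; then 5, −78 → −20 °C; H2O
Reagents that add atoms: none
Why: Directed ortho-metalation should occur at the carbon flanked by the two MOM ethers (the bulky silyl ether is a poor director), and aryllithium 9 then adds to the open hydroxy-aldehyde form of the lactol (carbonyl addition), the new carbinol centre being formed as a mixture that is removed in step 7.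

Step 6
Reactants: 10 (2S)-1-[2,6-bis(MOM-oxy)-4-(TIPS-oxy)phenyl]-2-[(2S)-1-hydroxypropan-2-yl]-5-methylhex-4-en-1-ol
Product: 11 (2S)-1-[2,6-bis(MOM-oxy)-4-(TIPS-oxy)phenyl]-2-[(2S)-1-(TBS-oxy)propan-2-yl]-5-methylhex-4-en-1-ol (both C1 epimers)
Conditions: t-BuMe2SiCl (1.1 equiv), imidazole, CH2Cl2, 0 °C
Reagents that add atoms: tert-butyl(chloro)dimethylsilane, CC(C)(C)[Si](C)(C)Cl
Why: The primary hydroxyl is far less hindered than the di-ortho-substituted benzylic carbinol, so monosilylation should be selective (silyl ether formation).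

Step 7
Reactants: 11 (2S)-1-[2,6-bis(MOM-oxy)-4-(TIPS-oxy)phenyl]-2-[(2S)-1-(TBS-oxy)propan-2-yl]-5-methylhex-4-en-1-ol
Product: 12 tert-butyl{(2S)-2-[(2R)-1-[2,6-bis(MOM-oxy)-4-(TIPS-oxy)phenyl]-5-methylhex-4-en-2-yl]propoxy}dimethylsilane
Conditions: Et3SiH, CF3CO2H, CH2Cl2, −40 °C; aq. NaHCO3
Reagents that add atoms: none
Why: Acid ionises the benzylic alcohol to a cation stabilised by three ring oxygens, which the silane should trap (ionic hydrogenation) at a temperature at which the acetals, the silyl ethers and the trisubstituted alkene are expected to survive.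

Step 8
Reactants: 12 tert-butyl{(2S)-2-[(2R)-1-[2,6-bis(MOM-oxy)-4-(TIPS-oxy)phenyl]-5-methylhex-4-en-2-yl]propoxy}dimethylsilane
Product: 13 2-[(2R)-2-[(2S)-1-(TBS-oxy)propan-2-yl]-5-methylhex-4-en-1-yl]-5-(TIPS-oxy)benzene-1,3-diol
Conditions: Me3SiOSO2CF3, 2,2′-bipyridyl, CH2Cl2, 0 °C → rt; then H2O
Reagents that add atoms: none
Why: The silyl triflate/bipyridyl pair should convert the aryl MOM ethers into aryl silyl ethers that hydrolyse on work-up (buffered acetal cleavage), under non-protic conditions that should spare the alkyl and aryl silyl ethers and the alkene.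

Step 9
Reactants: 14 2,4-dihydroxybenzaldehyde
Product: 15 2,4-bis(TBS-oxy)benzaldehyde
Conditions: t-BuMe2SiCl (2.4 equiv), imidazole, DMF, rt
Reagents that add atoms: tert-butyl(chloro)dimethylsilane, CC(C)(C)[Si](C)(C)Cl
Why: Standard silylation of both phenols (silyl ether formation) masks them for the olefination and the Lewis acid step.

Step 10
Reactants: 15 2,4-bis(TBS-oxy)benzaldehyde; 16 ethyl 2-oxo-3-(triphenyl-λ5-phosphanylidene)propanoate
Product: 17 ethyl (3E)-4-[2,4-bis(TBS-oxy)phenyl]-2-oxobut-3-enoate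
Conditions: toluene, 90 °C
Reagents that add atoms: none
Why: The stabilised ylide should give the (E)-enone selectively (Wittig olefination) and brings in C2, C3, C4 and the ester carbon that is excised in step 13.

Step 11
Reactants: 13 2-[(2R)-2-[(2S)-1-(TBS-oxy)propan-2-yl]-5-methylhex-4-en-1-yl]-5-(TIPS-oxy)benzene-1,3-diol; 17 ethyl (3E)-4-[2,4-bis(TBS-oxy)phenyl]-2-oxobut-3-enoate
Product: 19 ethyl (2S)-2-[2,4-bis(TBS-oxy)phenyl]-4,7-dihydroxy-8-[(2R)-2-[(2S)-1-(TBS-oxy)propan-2-yl]-5-methylhex-4-en-1-yl]-5-(TIPS-oxy)-3,4-dihydro-2H-chromene-4-carboxylate (C4 left open), via oxa-Michael adduct 18 (not isolated)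
Conditions: Mg(OSO2CF3)2 (20 mol %), (S,S)-2,2′-(propane-2,2-diyl)bis(4-tert-butyl-4,5-dihydro-1,3-oxazole) (22 mol %), 4 Å molecular sieves, CH2Cl2, 0 °C → rt; 13 (1.2 equiv)
Reagents that add atoms: none
Why: The magnesium triflate–bisoxazoline complex chelates the 1,2-dicarbonyl unit of 17, a phenolic oxygen of 13 (the future O1; both free hydroxyls are equivalent) adds reversibly to the γ-carbon (intermolecular oxa-Michael addition) to give 18, and the still-chelated keto group is then attacked by the only free carbon ortho to that oxygen (the future C4a) in an irreversible Friedel–Crafts hydroxyalkylation that closes ring C in the 6-exo-trig mode. The closest known reaction type is the bisoxazoline–magnesium triflate catalysed tandem oxa-Michael/Friedel–Crafts reaction of electron-rich phenols with β,γ-unsaturated α-keto esters, which gives 4-hydroxychromane-4-carboxylates. C2 is the only new stereocentre that is kept: the chiral ligand shields one face of the chelated enone and lets only one C2 epimer of the reversibly formed adduct 18 go on to ring closure, while the C4 carbinol centre is destroyed in step 13. Three selectivities are needed: oxygen before carbon attack at the γ-carbon (each free ring carbon of 13 is flanked by a hydroxyl and the bulky silyloxy group, and the oxygen addition is reversible and drained by the ring closure); 8-alkyl instead of 6-alkyl regiochemistry (O5 is silylated, so only a hydroxyl next to the side chain can add, and it has a single free ortho carbon); and mono-annulation (13 is used in slight excess, since 19 keeps one free hydroxyl whose ortho carbon is more hindered). Any minor C2 epimer is a diastereomer because of the two side-chain centres and should be removable by chromatography at this stage.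

Step 12
Reactants: 19 ethyl (2S)-2-[2,4-bis(TBS-oxy)phenyl]-4,7-dihydroxy-8-[(2R)-2-[(2S)-1-(TBS-oxy)propan-2-yl]-5-methylhex-4-en-1-yl]-5-(TIPS-oxy)-3,4-dihydro-2H-chromene-4-carboxylate
Product: 20 (2S)-2-[2,4-bis(TBS-oxy)phenyl]-4-(hydroxymethyl)-8-[(2R)-2-[(2S)-1-(TBS-oxy)propan-2-yl]-5-methylhex-4-en-1-yl]-5-(TIPS-oxy)-3,4-dihydro-2H-chromene-4,7-diol
Conditions: LiBH4, THF, 0 °C; H2O
Reagents that add atoms: none
Why: Lithium borohydride should reduce the α-hydroxy ester, assisted by the neighbouring hydroxyl, and leave silyl ethers, alkene and C2 untouched (ester reduction).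

Step 13
Reactants: 20 (2S)-2-[2,4-bis(TBS-oxy)phenyl]-4-(hydroxymethyl)-8-[(2R)-2-[(2S)-1-(TBS-oxy)propan-2-yl]-5-methylhex-4-en-1-yl]-5-(TIPS-oxy)-3,4-dihydro-2H-chromene-4,7-diol
Product: 21 (2S)-2-[2,4-bis(TBS-oxy)phenyl]-7-hydroxy-8-[(2R)-2-[(2S)-1-(TBS-oxy)propan-2-yl]-5-methylhex-4-en-1-yl]-5-(TIPS-oxy)-2,3-dihydro-4H-chromen-4-one
Conditions: NaIO4, THF/pH 7 phosphate buffer, 0 °C
Reagents that add atoms: none
Why: Periodate should cleave the 1,2-diol between C4 and the hydroxymethyl carbon much faster than it attacks the phenol, giving the C4 ketone and formaldehyde (glycol cleavage) under neutral conditions that should not open ring C.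

Step 14
Reactants: 21 (2S)-2-[2,4-bis(TBS-oxy)phenyl]-7-hydroxy-8-[(2R)-2-[(2S)-1-(TBS-oxy)propan-2-yl]-5-methylhex-4-en-1-yl]-5-(TIPS-oxy)-2,3-dihydro-4H-chromen-4-one
Product: 22 (2S)-2-(2,4-dihydroxyphenyl)-5,7-dihydroxy-8-[(2R)-2-[(2S)-1-hydroxypropan-2-yl]-5-methylhex-4-en-1-yl]-2,3-dihydro-4H-chromen-4-one
Conditions: Et3N·3HF, THF/MeCN, rt
Reagents that add atoms: none
Why: Amine-buffered hydrogen fluoride should remove all four silyl groups (desilylation) under weakly acidic conditions in which the flavanone C2 centre and the trisubstituted alkene are expected to be stable.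

**Compound list**

1 | (4S)-4-methyloxolan-2-one | C[C@@H]1COC(=O)C1 | starting material
2 | 1-bromo-3-methylbut-2-ene | CC(C)=CCBr | starting material
3 | lithium (4S)-4-methyl-4,5-dihydrofuran-2-olate | C[C@@H]1COC([O-])=C1.[Li+] | intermediate
4 | (3S,4S)-4-methyl-3-(3-methylbut-2-en-1-yl)oxolan-2-one | CC(C)=CC[C@@H]1C(=O)OC[C@H]1C | intermediate
5 | (3S,4S)-4-methyl-3-(3-methylbut-2-en-1-yl)oxolan-2-ol (both anomers) | CC(C)=CC[C@@H]1C(O)OC[C@H]1C | intermediate
6 | benzene-1,3,5-triol | Oc1cc(O)cc(O)c1 | starting material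
7 | 5-(TIPS-oxy)benzene-1,3-diol | Oc1cc(O)cc(O[Si](C(C)C)(C(C)C)C(C)C)c1 | intermediate
8 | [3,5-bis(methoxymethoxy)phenoxy]tri(propan-2-yl)silane | COCOc1cc(OCOC)cc(O[Si](C(C)C)(C(C)C)C(C)C)c1 | intermediate
9 | [2,6-bis(MOM-oxy)-4-(TIPS-oxy)phenyl]lithium | [Li]c1c(OCOC)cc(O[Si](C(C)C)(C(C)C)C(C)C)cc1OCOC | intermediate
10 | (2S)-1-[2,6-bis(MOM-oxy)-4-(TIPS-oxy)phenyl]-2-[(2S)-1-hydroxypropan-2-yl]-5-methylhex-4-en-1-ol (both C1 epimers) | CC(C)=CC[C@H](C(O)c1c(OCOC)cc(O[Si](C(C)C)(C(C)C)C(C)C)cc1OCOC)[C@H](C)CO | intermediate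
11 | (2S)-1-[2,6-bis(MOM-oxy)-4-(TIPS-oxy)phenyl]-2-[(2S)-1-(TBS-oxy)propan-2-yl]-5-methylhex-4-en-1-ol (both C1 epimers) | CC(C)=CC[C@H](C(O)c1c(OCOC)cc(O[Si](C(C)C)(C(C)C)C(C)C)cc1OCOC)[C@H](C)CO[Si](C)(C)C(C)(C)C | intermediate
12 | tert-butyl{(2S)-2-[(2R)-1-[2,6-bis(MOM-oxy)-4-(TIPS-oxy)phenyl]-5-methylhex-4-en-2-yl]propoxy}dimethylsilane | CC(C)=CC[C@H](Cc1c(OCOC)cc(O[Si](C(C)C)(C(C)C)C(C)C)cc1OCOC)[C@H](C)CO[Si](C)(C)C(C)(C)C | intermediate
13 | 2-[(2R)-2-[(2S)-1-(TBS-oxy)propan-2-yl]-5-methylhex-4-en-1-yl]-5-(TIPS-oxy)benzene-1,3-diol | CC(C)=CC[C@H](Cc1c(O)cc(O[Si](C(C)C)(C(C)C)C(C)C)cc1O)[C@H](C)CO[Si](C)(C)C(C)(C)C | intermediate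
14 | 2,4-dihydroxybenzaldehyde | O=Cc1ccc(O)cc1O | starting material
15 | 2,4-bis(TBS-oxy)benzaldehyde | O=Cc1ccc(O[Si](C)(C)C(C)(C)C)cc1O[Si](C)(C)C(C)(C)C | intermediate
16 | ethyl 2-oxo-3-(triphenyl-λ5-phosphanylidene)propanoate | CCOC(=O)C(=O)C=P(c1ccccc1)(c1ccccc1)c1ccccc1 | starting material
17 | ethyl (3E)-4-[2,4-bis(TBS-oxy)phenyl]-2-oxobut-3-enoate | CCOC(=O)C(=O)/C=C/c1ccc(O[Si](C)(C)C(C)(C)C)cc1O[Si](C)(C)C(C)(C)C | intermediate
18 | ethyl (4S)-4-[2,4-bis(TBS-oxy)phenyl]-4-{3-hydroxy-2-[(2R)-2-[(2S)-1-(TBS-oxy)propan-2-yl]-5-methylhex-4-en-1-yl]-5-(TIPS-oxy)phenoxy}-2-oxobutanoate | CC(C)=CC[C@H](Cc1c(O)cc(O[Si](C(C)C)(C(C)C)C(C)C)cc1O[C@H](c1ccc(O[Si](C)(C)C(C)(C)C)cc1O[Si](C)(C)C(C)(C)C)CC(=O)C(=O)OCC)[C@H](C)CO[Si](C)(C)C(C)(C)C | intermediate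
19 | ethyl (2S)-2-[2,4-bis(TBS-oxy)phenyl]-4,7-dihydroxy-8-[(2R)-2-[(2S)-1-(TBS-oxy)propan-2-yl]-5-methylhex-4-en-1-yl]-5-(TIPS-oxy)-3,4-dihydro-2H-chromene-4-carboxylate (C4 left open) | CC(C)=CC[C@H](Cc1c(O)cc(O[Si](C(C)C)(C(C)C)C(C)C)c2c1O[C@H](c1ccc(O[Si](C)(C)C(C)(C)C)cc1O[Si](C)(C)C(C)(C)C)CC2(O)C(=O)OCC)[C@H](C)CO[Si](C)(C)C(C)(C)C | intermediate
20 | (2S)-2-[2,4-bis(TBS-oxy)phenyl]-4-(hydroxymethyl)-8-[(2R)-2-[(2S)-1-(TBS-oxy)propan-2-yl]-5-methylhex-4-en-1-yl]-5-(TIPS-oxy)-3,4-dihydro-2H-chromene-4,7-diol (C4 left open) | CC(C)=CC[C@H](Cc1c(O)cc(O[Si](C(C)C)(C(C)C)C(C)C)c2c1O[C@H](c1ccc(O[Si](C)(C)C(C)(C)C)cc1O[Si](C)(C)C(C)(C)C)CC2(O)CO)[C@H](C)CO[Si](C)(C)C(C)(C)C | intermediate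
21 | (2S)-2-[2,4-bis(TBS-oxy)phenyl]-7-hydroxy-8-[(2R)-2-[(2S)-1-(TBS-oxy)propan-2-yl]-5-methylhex-4-en-1-yl]-5-(TIPS-oxy)-2,3-dihydro-4H-chromen-4-one | CC(C)=CC[C@H](Cc1c(O)cc(O[Si](C(C)C)(C(C)C)C(C)C)c2c1O[C@H](c1ccc(O[Si](C)(C)C(C)(C)C)cc1O[Si](C)(C)C(C)(C)C)CC2=O)[C@H](C)CO[Si](C)(C)C(C)(C)C | intermediate
22 | (2S)-2-(2,4-dihydroxyphenyl)-5,7-dihydroxy-8-[(2R)-2-[(2S)-1-hydroxypropan-2-yl]-5-methylhex-4-en-1-yl]-2,3-dihydro-4H-chromen-4-one | CC(C)=CC[C@H](Cc1c(O)cc(O)c2c1O[C@H](c1ccc(O)cc1O)CC2=O)[C@H](C)CO | target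

**Step count and risks**

Total step count: 14. Longest linear sequence: 10 steps (1, 2, 5, 6, 7, 8, 11, 12, 13, 14).

Steps most likely to fail:

1. Step 11. What may go wrong: insufficient facial control in the oxa-Michael/Friedel–Crafts cascade with this hindered, very electron-rich phenol; carbon instead of oxygen attack at the γ-carbon (which leads to the 4-aryl chromane series); or a second annulation at O7/C6. Fallback, setting out from 13 and coming back at 21: the magnesium bis-phenolate of 13 (EtMgBr, toluene) is C-acylated ortho to oxygen with tert-butyl 3-chloro-3-oxopropanoate to give the tert-butyl β-keto ester F1. Knoevenagel condensation of F1 with aldehyde 15 (piperidine, AcOH, benzene, reflux) gives the alkylidene β-keto ester F2. A cinchona-alkaloid-derived bifunctional thiourea (the pseudo-enantiomer that gives 2S) then closes ring C by enantioselective 6-endo-trig oxa-Michael addition to the tert-butyl 4-oxochromane-3-carboxylate F3. p-Toluenesulfonic acid in warm toluene finally removes the ester group by loss of 2-methylpropene and carbon dioxide, which gives 21.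

2. Step 5. What may go wrong: slow opening of the lithium lactolate, so that the hindered aryllithium acts as a base (proton transfer, recovered lactol) instead of adding to the carbonyl group. Fallback, setting out from 4 and 9 and coming back at 11: aryllithium 9 is added to lactone 4 at −78 °C; the lithium hemiketal collapses only on work-up, so the hydroxy ketone F4 is formed without exposing its α-centre to base. Silylation of the primary hydroxyl (t-BuMe2SiCl, imidazole) gives the silyl ether F5, and LiAlH4 in THF at 0 °C reduces the hindered aryl ketone to carbinol 11.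

3. Step 7. What may go wrong: loss of acetal or silyl protecting groups under the acid, or trapping of the benzylic cation by the silyl ether oxygen or the alkene instead of by the silane. Fallback, setting out from 11 and coming back at 12: the carbinol is converted into the S-methyl xanthate F6 (NaH, CS2, MeI, THF), which is reduced with Bu3SnH and azobisisobutyronitrile in toluene at 80 °C (Barton–McCombie deoxygenation). The benzylic radical has no favourable cyclisation onto the alkene, and no acid is involved.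

Further compounds
F1 | step 11 | tert-butyl 3-{2,4-dihydroxy-3-[(2R)-2-[(2S)-1-(TBS-oxy)propan-2-yl]-5-methylhex-4-en-1-yl]-6-(TIPS-oxy)phenyl}-3-oxopropanoate | CC(C)=CC[C@H](Cc1c(O)cc(O[Si](C(C)C)(C(C)C)C(C)C)c(C(=O)CC(=O)OC(C)(C)C)c1O)[C@H](C)CO[Si](C)(C)C(C)(C)C
F2 | step 11 | tert-butyl 3-[2,4-bis(TBS-oxy)phenyl]-2-{2,4-dihydroxy-3-[(2R)-2-[(2S)-1-(TBS-oxy)propan-2-yl]-5-methylhex-4-en-1-yl]-6-(TIPS-oxy)benzoyl}prop-2-enoate (alkene geometry open) | CC(C)=CC[C@H](Cc1c(O)cc(O[Si](C(C)C)(C(C)C)C(C)C)c(C(=O)C(=Cc2ccc(O[Si](C)(C)C(C)(C)C)cc2O[Si](C)(C)C(C)(C)C)C(=O)OC(C)(C)C)c1O)[C@H](C)CO[Si](C)(C)C(C)(C)C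
F3 | step 11 | tert-butyl (2S)-2-[2,4-bis(TBS-oxy)phenyl]-7-hydroxy-8-[(2R)-2-[(2S)-1-(TBS-oxy)propan-2-yl]-5-methylhex-4-en-1-yl]-4-oxo-5-(TIPS-oxy)-3,4-dihydro-2H-chromene-3-carboxylate (C3 left open) | CC(C)=CC[C@H](Cc1c(O)cc(O[Si](C(C)C)(C(C)C)C(C)C)c2c1O[C@H](c1ccc(O[Si](C)(C)C(C)(C)C)cc1O[Si](C)(C)C(C)(C)C)C(C(=O)OC(C)(C)C)C2=O)[C@H](C)CO[Si](C)(C)C(C)(C)C
F4 | step 5 | (2S)-1-[2,6-bis(MOM-oxy)-4-(TIPS-oxy)phenyl]-2-[(2S)-1-hydroxypropan-2-yl]-5-methylhex-4-en-1-one | CC(C)=CC[C@H](C(=O)c1c(OCOC)cc(O[Si](C(C)C)(C(C)C)C(C)C)cc1OCOC)[C@H](C)CO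
F5 | step 5 | (2S)-1-[2,6-bis(MOM-oxy)-4-(TIPS-oxy)phenyl]-2-[(2S)-1-(TBS-oxy)propan-2-yl]-5-methylhex-4-en-1-one | CC(C)=CC[C@H](C(=O)c1c(OCOC)cc(O[Si](C(C)C)(C(C)C)C(C)C)cc1OCOC)[C@H](C)CO[Si](C)(C)C(C)(C)C
F6 | step 7 | O-{(2S)-1-[2,6-bis(MOM-oxy)-4-(TIPS-oxy)phenyl]-2-[(2S)-1-(TBS-oxy)propan-2-yl]-5-methylhex-4-en-1-yl} S-methyl carbonodithioate (both C1 epimers) | CC(C)=CC[C@H](C(OC(=S)SC)c1c(OCOC)cc(O[Si](C(C)C)(C(C)C)C(C)C)cc1OCOC)[C@H](C)CO[Si](C)(C)C(C)(C)C
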